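**Plan** (germacrane numbering: ring C1–C10; lactone O on C6, C11 = lactone α-carbon, C12 = lactone C=O, C13 = exocyclic CH2; C14 = CO2Me on C10; C15 = CH2OH on C4; target is 6R,7S,8S,9S with both ring alkenes cis within the ring)
1. Retrosynthesis cuts C1=C10 of the ten-membered ring (ring-closing metathesis), then the lactone bond C7–C11 (ring O–C6–C7–C11–C12 opened to an O6 acrylate plus a C7–C8 epoxide), then C5–C6 (Nozaki–Hiyama–Kishi) and C9–C10 (Morita–Baylis–Hillman).
2. Enabling feature: the β-carbon C7 of the γ-lactone ring carries the oxygenated carbon C8, and the C8–O bond is anti to C7–C11. This is the pattern left when a trans C7–C8 epoxide is opened at C7 by the α-carbon of an acrylate held on O6.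
3. Forward: a C6–C10/C14 epoxy aldehyde (asymmetric MBH, then organocatalytic epoxidation) is joined to a C1–C5/C15 alkenyl iodide (syn-carbocupration). Acryloylation and a phosphine-mediated closure then build the α-methylene lactone, the two esters are installed, and the ten-membered carbocycle is closed last.
4. Stereochemistry: C9 from the β-isocupreidine MBH step; C7/C8 from catalyst-controlled enal epoxidation; C6 from Felkin–Anh addition to the epoxy aldehyde; C7 is then inverted in the lactone closure. C4=C5 geometry comes from syn-carbocupration and C1=C10 geometry from the ring constraint.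

Key step: step 9

Assumption: the four building blocks, β-isocupreidine and the (S)-diarylprolinol silyl ether are taken as purchasable; TBS = tert-butyldimethylsilyl, TBDPS = tert-butyldiphenylsilyl, HFIP = 1,1,1,3,3,3-hexafluoropropan-2-yl.

**Step 1**
Reactants: 1 (2E)-4,4-dimethoxybut-2-enal; 2 HFIP prop-2-enoate
Product: 3 HFIP (3R,4E)-3-hydroxy-6,6-dimethoxy-2-methylidenehex-4-enoate
Conditions: β-isocupreidine (10 mol%), DMF, −55 °C
Reagents that add atoms: none
Why: Asymmetric Morita–Baylis–Hillman reaction: β-isocupreidine adds to the activated acrylate 2, the ammonium enolate attacks the aldehyde carbonyl of 1 (1,2-addition; enal C=C and acetal untouched), and the catalyst's phenolic OH directs the aldol step so that the C9 carbinol should form as the (R)-enantiomer.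

**Step 2**
Reactants: 3 HFIP ester MBH adduct
Product: 4 methyl (3R,4E)-3-hydroxy-6,6-dimethoxy-2-methylidenehex-4-enoate
Conditions: MeOH, Et3N, rt
Reagents that add atoms: methanol, CO
Why: Transesterification of the activated hexafluoroisopropyl ester by methanol under mild amine base; the C9 stereocentre and the acrylate are not affected.

**Step 3**
Reactants: 4 methyl ester MBH adduct
Product: 5 methyl (3R,4E)-3-[(tert-butyldimethylsilyl)oxy]-6,6-dimethoxy-2-methylidenehex-4-enoate
Conditions: TBSCl, imidazole, DMF, rt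
Reagents that add atoms: tert-butyldimethylsilyl chloride, CC(C)(C)[Si](C)(C)Cl
Why: Silylation of the secondary allylic alcohol under non-acidic conditions that spare the acetal; the TBS ether survives the later acetal hydrolysis and, unlike an acyl group, cannot be displaced in an SN2' sense by the phosphine of step 9.

**Step 4**
Reactants: 5 TBS ether acetal
Product: 6 methyl (3R,4E)-3-[(tert-butyldimethylsilyl)oxy]-2-methylidene-6-oxohex-4-enoate
Conditions: TsOH·H2O (5 mol%), THF/H2O (4:1), 0 °C → rt
Reagents that add atoms: water, O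
Why: Acid-catalysed hydrolysis of the allylic dimethyl acetal (fast because the oxocarbenium ion is allylic) leaves the secondary TBS ether and the ester intact and keeps the E geometry.

**Step 5**
Reactants: 6 enal
Product: 7 methyl (3S)-3-[(tert-butyldimethylsilyl)oxy]-3-[(2S,3S)-3-formyloxiran-2-yl]-2-methylidenepropanoate
Conditions: (S)-2-{bis[3,5-bis(trifluoromethyl)phenyl][(trimethylsilyl)oxy]methyl}pyrrolidine (10 mol%), 35% aq. H2O2, CH2Cl2, rt
Reagents that add atoms: hydrogen peroxide, OO
Why: Iminium-catalysed nucleophilic epoxidation of an enal: H2O2 adds to C8 of the iminium ion on the face left open by the diaryl(silyloxy)methyl group and the enamine closes the trans-epoxide, so the catalyst (the antipode of the one that gives (2R,3S)-epoxy aldehydes from simple (E)-enals) should set C7 and C8 by catalyst control over the remote C9 centre.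

**Step 6**
Reactants: 8 but-3-en-1-ylmagnesium bromide (0.5 M in THF); 9 tert-butyl(diphenyl)(prop-2-yn-1-yloxy)silane
Product: 12 tert-butyl{[(2E)-2-(iodomethylidene)hex-5-en-1-yl]oxy}diphenylsilane, via but-3-en-1-ylcopper 10 (not isolated), via alkenylcopper 11 (not isolated)
Conditions: CuBr·SMe2 (1.0 equiv), THF/Me2S, −45 °C; then 9, −45 → −20 °C; then I2, −60 → 0 °C
Reagents that add atoms: iodine, II
Why: Syn-carbocupration of a terminal alkyne (Normant type): the butenyl group adds to the internal carbon and copper to the terminal carbon on the same side, the bulky non-coordinating silyl ether in THF disfavouring the oxygen-directed reverse regiochemistry, and iodinolysis with retention gives the (E)-iodide with iodine cis to the butenyl chain, i.e. the cis C6–C5=C4–C3 arrangement of the ring.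

**Step 7**
Reactants: 7 epoxy aldehyde; 12 alkenyl iodide
Product: 13 epoxy alcohol, methyl (3S)-3-[(tert-butyldimethylsilyl)oxy]-3-{(2S,3R)-3-[(1R,2E)-3-({[tert-butyl(diphenyl)silyl]oxy}methyl)-1-hydroxyhepta-2,6-dien-1-yl]oxiran-2-yl}-2-methylidenepropanoate
Conditions: CrCl2 (4 equiv), NiCl2 (2 mol%), DMSO, rt
Reagents that add atoms: none
Why: Nozaki–Hiyama–Kishi coupling: the nickel-catalysed, chromium-mediated addition of the alkenyl iodide is selective for the aldehyde over both esters and the epoxide and keeps the alkene geometry, and polar Felkin–Anh attack anti to the C7–O bond of the epoxide should favour the erythro (6R) epoxy alcohol.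

**Step 8**
Reactants: 13 epoxy alcohol
Product: 14 O6 acrylate of 13 (6R,7R,8S,9S)
Conditions: acryloyl chloride, i-Pr2NEt, CH2Cl2, −78 → 0 °C
Reagents that add atoms: acryloyl chloride, C=CC(=O)Cl
Why: Acylation of the secondary alcohol with an acid chloride and a hindered amine at low temperature; no stereocentre is touched and the epoxide is stable to these conditions.

**Step 9**
Reactants: 14 epoxy acrylate
Product: 17 C8-hydroxy α-methylene-γ-lactone (6R,7R,8S,9S), via phosphonium enolate 15 (not isolated), via phosphonium alkoxide 16 (not isolated)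
Conditions: PMe3 (1.2 equiv), t-BuOH, 0.005 M, rt → 40 °C
Reagents that add atoms: none
Why: Proposed new method: PMe3 adds reversibly to the unsubstituted O6 acrylate of 14 to give the β-phosphonio ester enolate 15, whose α-carbon C11 opens the epoxide at C7 from the side opposite to the epoxide oxygen to give the phosphonium alkoxide 16, and the C8 alkoxide (relayed by t-BuOH) removes the C11 proton so that PMe3 is expelled and the exocyclic C11=C13 methylene of 17 appears. The closest known reaction type is the trialkylphosphine-mediated intramolecular Morita–Baylis–Hillman alkylation of enones by tethered epoxides and alkyl halides; the extension here is to an acrylate ester whose alkoxy oxygen becomes part of the new ring. The γ-lactone ring (O–C6–C7–C11–C12) closes in the 5-exo-tet mode, the breaking C7–O bond lying outside the new ring, and the 6-endo alternative at C8 is geometrically disfavoured. The one new stereocentre, C7, is fixed by SN2 inversion of the enantio-defined trans-epoxide, which leaves the C8 oxygen anti to the new C7–C11 bond and, with the (6R) carbinol, gives the trans-β,γ-disubstituted lactone of the target. The step needs the phosphine to choose the O6 acrylate over the C10 acrylate and the enolate to cyclise before it oligomerises: the 2-substituted C10 acrylate is a far poorer phosphine acceptor and its silyl ether is no leaving group for an SN2' displacement, while high dilution in t-BuOH suppresses Rauhut–Currier coupling and activates the epoxide by hydrogen bonding. Because phosphine addition is reversible, the minor s-cis ester rotamer needed for closure can be funnelled through under Curtin–Hammett control.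

**Step 10**
Reactants: 17 hydroxy lactone
Product: 18 C8 tiglate, methyl (3S,4S)-3-[(tert-butyldimethylsilyl)oxy]-4-{(2R,3S)-2-[(1E)-2-({[tert-butyl(diphenyl)silyl]oxy}methyl)hexa-1,5-dien-1-yl]-4-methylidene-5-oxooxolan-3-yl}-2-methylidene-4-{[(2E)-2-methylbut-2-enoyl]oxy}butanoate
Conditions: tiglic acid, 2,4,6-trichlorobenzoyl chloride, Et3N, toluene, rt; then 17, DMAP, rt
Reagents that add atoms: tiglic acid ((2E)-2-methylbut-2-enoic acid), C/C=C(\C)C(=O)O
Why: Yamaguchi esterification: the mixed anhydride of tiglic acid acylates the hindered C8 alcohol under DMAP catalysis without the deconjugation that an acid chloride/amine ketene pathway could cause, and direct lactone migration to O8 is not expected because it would need a strained bicyclo[2.2.1] orthoester-type intermediate.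

**Step 11**
Reactants: 18 tiglate
Product: 19 C9 alcohol (6R,7S,8S,9S), methyl (3S,4S)-4-{(2R,3S)-2-[(1E)-2-({[tert-butyl(diphenyl)silyl]oxy}methyl)hexa-1,5-dien-1-yl]-4-methylidene-5-oxooxolan-3-yl}-3-hydroxy-2-methylidene-4-{[(2E)-2-methylbut-2-enoyl]oxy}butanoate
Conditions: HF·pyridine, pyridine, THF, 0 °C
Reagents that add atoms: none
Why: Fluoride-mediated desilylation: a secondary TBS ether is cleaved much faster than a primary TBDPS ether by pyridine-buffered HF·pyridine, and the mildly acidic medium avoids acyl migration from O8 to O9 and conjugate addition to the lactone.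

**Step 12**
Reactants: 19 C9 alcohol
Product: 20 C9 acetate, methyl (3S,4S)-3-(acetyloxy)-4-{(2R,3S)-2-[(1E)-2-({[tert-butyl(diphenyl)silyl]oxy}methyl)hexa-1,5-dien-1-yl]-4-methylidene-5-oxooxolan-3-yl}-2-methylidene-4-{[(2E)-2-methylbut-2-enoyl]oxy}butanoate
Conditions: Ac2O, pyridine, DMAP (cat.), CH2Cl2, 0 °C
Reagents that add atoms: acetic anhydride, CC(=O)OC(C)=O
Why: Standard acetylation of the secondary allylic C9 alcohol, done directly after its release so that the tiglate has no time to migrate.

**Step 13**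
Reactants: 20 acyclic triene lactone
Product: 21 methyl (3aS,4S,5S,6E,10E,11aR)-5-(acetyloxy)-10-({[tert-butyl(diphenyl)silyl]oxy}methyl)-3-methylidene-4-{[(2E)-2-methylbut-2-enoyl]oxy}-2-oxo-2,3,3a,4,5,8,9,11a-octahydrocyclodeca[b]furan-6-carboxylate
Conditions: second-generation Hoveyda–Grubbs catalyst (15 mol%), toluene, 0.5 mM, 80 °C
Reagents that add atoms: none
Why: Ring-closing olefin metathesis: the catalyst should load on the monosubstituted C1 alkene and close onto the methylene of the C10 acrylate with loss of ethene, the cis arrangement of C2 and C9 about the new double bond being the one the ten-membered ring can hold and also the thermodynamically preferred (E)-enoate, while the cis C4=C5 bond and the trans-lactone act as turn elements.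

**Step 14**
Reactants: 21 macrocyclic TBDPS ether
Product: 22 CNP0216801.5, methyl (3aS,4S,5S,6E,10E,11aR)-5-(acetyloxy)-10-(hydroxymethyl)-3-methylidene-4-{[(2E)-2-methylbut-2-enoyl]oxy}-2-oxo-2,3,3a,4,5,8,9,11a-octahydrocyclodeca[b]furan-6-carboxylate
Conditions: HF·pyridine, THF, rt
Reagents that add atoms: none
Why: Fluoride cleavage of the primary TBDPS ether under mildly acidic conditions that leave the acetate, tiglate, methyl ester and α-methylene lactone untouched, giving the target.

**Compound list**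
1 | (2E)-4,4-dimethoxybut-2-enal | COC(OC)/C=C/C=O | starting material
2 | 1,1,1,3,3,3-hexafluoropropan-2-yl prop-2-enoate | C=CC(=O)OC(C(F)(F)F)C(F)(F)F | starting material
3 | 1,1,1,3,3,3-hexafluoropropan-2-yl (3R,4E)-3-hydroxy-6,6-dimethoxy-2-methylidenehex-4-enoate | COC(OC)/C=C/[C@@H](O)C(=C)C(=O)OC(C(F)(F)F)C(F)(F)F | intermediate
4 | methyl (3R,4E)-3-hydroxy-6,6-dimethoxy-2-methylidenehex-4-enoate | COC(OC)/C=C/[C@@H](O)C(=C)C(=O)OC | intermediate
5 | methyl (3R,4E)-3-[(tert-butyldimethylsilyl)oxy]-6,6-dimethoxy-2-methylidenehex-4-enoate | COC(OC)/C=C/[C@@H](O[Si](C)(C)C(C)(C)C)C(=C)C(=O)OC | intermediate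
6 | methyl (3R,4E)-3-[(tert-butyldimethylsilyl)oxy]-2-methylidene-6-oxohex-4-enoate | O=C/C=C/[C@@H](O[Si](C)(C)C(C)(C)C)C(=C)C(=O)OC | intermediate
7 | methyl (3S)-3-[(tert-butyldimethylsilyl)oxy]-3-[(2S,3S)-3-formyloxiran-2-yl]-2-methylidenepropanoate | O=C[C@H]1O[C@@H]1[C@@H](O[Si](C)(C)C(C)(C)C)C(=C)C(=O)OC | intermediate
8 | but-3-en-1-ylmagnesium bromide | C=CCC[Mg]Br | starting material
9 | tert-butyl(diphenyl)(prop-2-yn-1-yloxy)silane | C#CCO[Si](c1ccccc1)(c1ccccc1)C(C)(C)C | starting material
10 | but-3-en-1-ylcopper (MgBr2 complex) | C=CCC[Cu] | intermediate (not isolated)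
11 | {(1E)-2-({[tert-butyl(diphenyl)silyl]oxy}methyl)hexa-1,5-dien-1-yl}copper | [Cu]/C=C(/CO[Si](c1ccccc1)(c1ccccc1)C(C)(C)C)CCC=C | intermediate (not isolated)
12 | tert-butyl{[(2E)-2-(iodomethylidene)hex-5-en-1-yl]oxy}diphenylsilane | I/C=C(/CO[Si](c1ccccc1)(c1ccccc1)C(C)(C)C)CCC=C | intermediate
13 | methyl (3S)-3-[(tert-butyldimethylsilyl)oxy]-3-{(2S,3R)-3-[(1R,2E)-3-({[tert-butyl(diphenyl)silyl]oxy}methyl)-1-hydroxyhepta-2,6-dien-1-yl]oxiran-2-yl}-2-methylidenepropanoate | O[C@H](/C=C(/CO[Si](c2ccccc2)(c2ccccc2)C(C)(C)C)CCC=C)[C@H]1O[C@@H]1[C@@H](O[Si](C)(C)C(C)(C)C)C(=C)C(=O)OC | intermediate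
14 | methyl (3S)-3-{(2S,3R)-3-[(1R,2E)-1-(acryloyloxy)-3-({[tert-butyl(diphenyl)silyl]oxy}methyl)hepta-2,6-dien-1-yl]oxiran-2-yl}-3-[(tert-butyldimethylsilyl)oxy]-2-methylidenepropanoate | C=CC(=O)O[C@H](/C=C(/CO[Si](c2ccccc2)(c2ccccc2)C(C)(C)C)CCC=C)[C@H]1O[C@@H]1[C@@H](O[Si](C)(C)C(C)(C)C)C(=C)C(=O)OC | intermediate
15 | β-(trimethylphosphonio) ester enolate from 14 (zwitterion) | C[P+](C)(C)CC=C([O-])O[C@H](/C=C(/CO[Si](c2ccccc2)(c2ccccc2)C(C)(C)C)CCC=C)[C@H]1O[C@@H]1[C@@H](O[Si](C)(C)C(C)(C)C)C(=C)C(=O)OC | intermediate (not isolated)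
16 | cyclised α-[(trimethylphosphonio)methyl] lactone C8 alkoxide (zwitterion, C11 epimers) | C[P+](C)(C)CC1C(=O)O[C@H](/C=C(/CO[Si](c2ccccc2)(c2ccccc2)C(C)(C)C)CCC=C)[C@H]1[C@H]([O-])[C@@H](O[Si](C)(C)C(C)(C)C)C(=C)C(=O)OC | intermediate (not isolated)
17 | methyl (3S,4S)-3-[(tert-butyldimethylsilyl)oxy]-4-{(2R,3R)-2-[(1E)-2-({[tert-butyl(diphenyl)silyl]oxy}methyl)hexa-1,5-dien-1-yl]-4-methylidene-5-oxooxolan-3-yl}-4-hydroxy-2-methylidenebutanoate | C=C1C(=O)O[C@H](/C=C(/CO[Si](c2ccccc2)(c2ccccc2)C(C)(C)C)CCC=C)[C@H]1[C@H](O)[C@@H](O[Si](C)(C)C(C)(C)C)C(=C)C(=O)OC | intermediate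
18 | methyl (3S,4S)-3-[(tert-butyldimethylsilyl)oxy]-4-{(2R,3S)-2-[(1E)-2-({[tert-butyl(diphenyl)silyl]oxy}methyl)hexa-1,5-dien-1-yl]-4-methylidene-5-oxooxolan-3-yl}-2-methylidene-4-{[(2E)-2-methylbut-2-enoyl]oxy}butanoate | C=C1C(=O)O[C@H](/C=C(/CO[Si](c2ccccc2)(c2ccccc2)C(C)(C)C)CCC=C)[C@H]1[C@H](OC(=O)/C(C)=C/C)[C@@H](O[Si](C)(C)C(C)(C)C)C(=C)C(=O)OC | intermediate
19 | methyl (3S,4S)-4-{(2R,3S)-2-[(1E)-2-({[tert-butyl(diphenyl)silyl]oxy}methyl)hexa-1,5-dien-1-yl]-4-methylidene-5-oxooxolan-3-yl}-3-hydroxy-2-methylidene-4-{[(2E)-2-methylbut-2-enoyl]oxy}butanoate | C=C1C(=O)O[C@H](/C=C(/CO[Si](c2ccccc2)(c2ccccc2)C(C)(C)C)CCC=C)[C@H]1[C@H](OC(=O)/C(C)=C/C)[C@@H](O)C(=C)C(=O)OC | intermediate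
20 | methyl (3S,4S)-3-(acetyloxy)-4-{(2R,3S)-2-[(1E)-2-({[tert-butyl(diphenyl)silyl]oxy}methyl)hexa-1,5-dien-1-yl]-4-methylidene-5-oxooxolan-3-yl}-2-methylidene-4-{[(2E)-2-methylbut-2-enoyl]oxy}butanoate | C=C1C(=O)O[C@H](/C=C(/CO[Si](c2ccccc2)(c2ccccc2)C(C)(C)C)CCC=C)[C@H]1[C@H](OC(=O)/C(C)=C/C)[C@@H](OC(C)=O)C(=C)C(=O)OC | intermediate
21 | methyl (3aS,4S,5S,6E,10E,11aR)-5-(acetyloxy)-10-({[tert-butyl(diphenyl)silyl]oxy}methyl)-3-methylidene-4-{[(2E)-2-methylbut-2-enoyl]oxy}-2-oxo-2,3,3a,4,5,8,9,11a-octahydrocyclodeca[b]furan-6-carboxylate | C=C1C(=O)O[C@@H]2/C=C(/CO[Si](c3ccccc3)(c3ccccc3)C(C)(C)C)CC/C=C(/C(=O)OC)[C@H](OC(C)=O)[C@@H](OC(=O)/C(C)=C/C)[C@@H]12 | intermediate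
22 | CNP0216801.5, methyl (3aS,4S,5S,6E,10E,11aR)-5-(acetyloxy)-10-(hydroxymethyl)-3-methylidene-4-{[(2E)-2-methylbut-2-enoyl]oxy}-2-oxo-2,3,3a,4,5,8,9,11a-octahydrocyclodeca[b]furan-6-carboxylate | C=C1C(=O)O[C@@H]2/C=C(/CO)CC/C=C(/C(=O)OC)[C@H](OC(C)=O)[C@@H](OC(=O)/C(C)=C/C)[C@@H]12 | target

**Step count and risks**
Total step count: 14. Longest linear sequence: 13 steps (steps 1–5 and 7–14); step 6 is the side branch.

1. Step 9 (lactone closure). What may go wrong: the phosphonium enolate of an acrylate ester may fail to alkylate the epoxide, intermolecular Rauhut–Currier oligomerisation may outrun the ring closure, or the silyl group may migrate from O9 to the freed O8 alkoxide. Fallback with known chemistry, setting out from 13: esterification with (diethoxyphosphoryl)acetic acid (DCC, DMAP, CH2Cl2) should give the O6 phosphonoacetate F1. Deprotonation with NaH (THF, 0 °C → rt) should let the stabilised carbanion open the epoxide at C7 in the same 5-exo sense and with the same inversion, giving the α-(diethoxyphosphoryl) lactone F2. Horner–Wadsworth–Emmons methylenation of F2 with aqueous formaldehyde and K2CO3 returns to the route at 17.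

2. Step 13 (ring-closing metathesis). What may go wrong: the propagating alkylidene has to engage a hindered 2-substituted acrylate against the strain of a ten-membered ring, so closure may stall or give oligomers, or the catalyst may be diverted onto the lactone methylene. Fallback, setting out from 13, inverts the order of events so that the ring is closed while only one acrylate-type olefin is present: the same metathesis conditions should give the ten-membered epoxy alcohol F3, and acryloylation the O6 acrylate F4. The phosphine-mediated closure of step 9 (or its phosphonate variant) run on the ring should then give the macrocyclic hydroxy lactone F5. Yamaguchi tiglation gives the C8 tiglate F6, buffered HF·pyridine the C9 alcohol F7, and acetylation returns to the route at 21.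

3. Step 7 (fragment coupling). What may go wrong: poor facial selectivity at C6 (erythro/threo mixture), or chloride opening of the epoxide by the Lewis-acidic chromium salts. Fallback, setting out from 13 as its C6 epimer mixture, replaces substrate-controlled C–C addition by chelation-controlled reduction: Dess–Martin periodinane (CH2Cl2, NaHCO3) should give the epoxy enone F8, and Zn(BH4)2 (Et2O, −20 °C), chelated between the ketone and epoxide oxygens, should deliver hydride to give the erythro alcohol, returning to the route at 13.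

**Further compounds**
F1 | step 9 | O6 (diethoxyphosphoryl)acetate of 13 | CCOP(=O)(OCC)CC(=O)O[C@H](/C=C(/CO[Si](c2ccccc2)(c2ccccc2)C(C)(C)C)CCC=C)[C@H]1O[C@@H]1[C@@H](O[Si](C)(C)C(C)(C)C)C(=C)C(=O)OC
F2 | step 9 | α-(diethoxyphosphoryl)-γ-lactone with free C8 hydroxyl (C11 epimers) | CCOP(=O)(OCC)C1C(=O)O[C@H](/C=C(/CO[Si](c2ccccc2)(c2ccccc2)C(C)(C)C)CCC=C)[C@H]1[C@H](O)[C@@H](O[Si](C)(C)C(C)(C)C)C(=C)C(=O)OC
F3 | step 13 | ten-membered epoxy alcohol (6-OH, trans-7,8-epoxide, 9-OTBS, 15-OTBDPS, C1=C10 closed) | O[C@@H]1/C=C(/CO[Si](c3ccccc3)(c3ccccc3)C(C)(C)C)CC/C=C(/C(=O)OC)[C@H](O[Si](C)(C)C(C)(C)C)[C@H]2O[C@H]12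
F4 | step 13 | O6 acrylate of F3 | C=CC(=O)O[C@@H]1/C=C(/CO[Si](c3ccccc3)(c3ccccc3)C(C)(C)C)CC/C=C(/C(=O)OC)[C@H](O[Si](C)(C)C(C)(C)C)[C@H]2O[C@H]12
F5 | step 13 | macrocyclic α-methylene lactone with 8-OH, 9-OTBS, 15-OTBDPS | C=C1C(=O)O[C@@H]2/C=C(/CO[Si](c3ccccc3)(c3ccccc3)C(C)(C)C)CC/C=C(/C(=O)OC)[C@H](O[Si](C)(C)C(C)(C)C)[C@@H](O)[C@@H]12
F6 | step 13 | C8 tiglate of F5 | C=C1C(=O)O[C@@H]2/C=C(/CO[Si](c3ccccc3)(c3ccccc3)C(C)(C)C)CC/C=C(/C(=O)OC)[C@H](O[Si](C)(C)C(C)(C)C)[C@@H](OC(=O)/C(C)=C/C)[C@@H]12
F7 | step 13 | C9 alcohol from F6 | C=C1C(=O)O[C@@H]2/C=C(/CO[Si](c3ccccc3)(c3ccccc3)C(C)(C)C)CC/C=C(/C(=O)OC)[C@H](O)[C@@H](OC(=O)/C(C)=C/C)[C@@H]12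
F8 | step 7 | epoxy enone (C6 ketone from 13) | O=C(/C=C(/CO[Si](c2ccccc2)(c2ccccc2)C(C)(C)C)CCC=C)[C@H]1O[C@@H]1[C@@H](O[Si](C)(C)C(C)(C)C)C(=C)C(=O)OC
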